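**Retrosynthetic overview**

1. The strategy rests on ring A: the C1 oxygen and C20 are cis on the adjacent carbons C1 and C10 (C10 quaternary). This is an aldol pattern O–C1–C10–C20, stored as the cis-fused β-lactone C1–O–C20(=O)–C10 and later opened by hydride to C1–OH and C20H2–OH.
2. Late stage, backwards from the target: H2 on the 16-methylene-15-ketone sets C16; ring D comes from C13–C16 bond formation (palladium-mediated cyclisation of the C15 enol silane onto C12=C13); ring C with C8 and C9 comes from a Diels–Alder addition of butadiene to the C8=C9 alkylidene acetoacetate lactone; the δ-lactone comes from Knoevenagel closure of the C20 acetoacetate onto the C9 aldehyde (ozonolysis of the C10 propenyl group).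
3. Key disconnection: C1–C10 and C1–O–C20 by isothiourea-catalysed aldol-lactonisation of an aldehyde acid (C1 aldehyde, C20 acid, C10 carrying propenyl and C5).
4. Aldehyde acid: C5–C10 bond by Ireland–Claisen rearrangement with chirality transfer from an (S)-allylic alcohol; pieces from diethyl isopropylidenemalonate, 2-(2-bromoethyl)-1,3-dioxane and (S)-but-3-yn-2-ol.
5. Ring order: ring A with the β-lactone, then the δ-lactone ring, then ring C, then ring D.

Key step: step 13

Remark on numbering: atoms carry the ent-kaurane numbers of the target: C1 (CH–OAc), C2, C3, C4 (CMe2), C5 (CH bearing the acid carbon C6), C10 (spiro), C20 (OCH2), C7 (lactone C=O), C8, C9, C11–C14, C15 (ketone), C16 (CH bearing methyl C17).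

Assumption: the alkenyl spectator on C10 is carried as (E)-prop-1-enyl (its methyl end comes from the chiral allylic alcohol that sets C5, and ozonolysis removes it), and C6 is carried as a tert-butyl ester. C5 is fixed before the key step and not by later equilibration, because an ester at C5 flanked by C4 and C10 has no reliable thermodynamic preference.

**Route**

Step 1
Reactants: 1 diethyl 2-(propan-2-ylidene)malonate; 2 2-(2-bromoethyl)-1,3-dioxane
Product: 4 diethyl 2-[4-(1,3-dioxan-2-yl)-2-methylbutan-2-yl]malonate, via Grignard reagent 3 (not isolated)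
Conditions: 2, Mg, THF, rt; then CuBr·SMe2 (5 mol %), 1, THF, −20 °C → rt; H2O work-up
Reagents that add atoms: none
Why: Copper-catalysed conjugate addition of a Grignard reagent to an alkylidene malonate, a doubly activated acceptor that accepts attack at a β,β-disubstituted carbon, builds the C4 quaternary centre with C1–C3 attached and C1 masked as an acetal.

Step 2
Reactants: 4 diethyl 2-[4-(1,3-dioxan-2-yl)-2-methylbutan-2-yl]malonate
Product: 5 ethyl 5-(1,3-dioxan-2-yl)-3,3-dimethylpentanoate
Conditions: LiCl, H2O, DMSO, 160 °C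
Reagents that add atoms: none
Why: Krapcho dealkoxycarbonylation removes one malonate ester under neutral conditions that leave the acetal intact.

Step 3
Reactants: 5 ethyl 5-(1,3-dioxan-2-yl)-3,3-dimethylpentanoate
Product: 6 5-(1,3-dioxan-2-yl)-3,3-dimethylpentanoic acid
Conditions: LiOH, THF–MeOH–H2O, 50 °C; then 1 M HCl to pH 4, 0 °C
Reagents that add atoms: lithium hydroxide, [Li+].[OH-]
Why: Saponification of the ethyl ester; the dioxane acetal is stable to base and to the brief, cold, mildly acidic work-up.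

Step 4
Reactants: 7 (S)-but-3-yn-2-ol
Product: 8 (S)-pent-2-yne-1,4-diol
Conditions: n-BuLi (2.2 equiv), THF, −78 → 0 °C; (CH2O)n, 0 °C → rt; H2O work-up
Reagents that add atoms: formaldehyde (from paraformaldehyde), C=O
Why: Hydroxymethylation of the lithium acetylide (generated with the alkoxide) by formaldehyde adds C20 without touching the carbinol stereocentre.

Step 5
Reactants: 8 (S)-pent-2-yne-1,4-diol
Product: 9 (S,E)-pent-2-ene-1,4-diol
Conditions: LiAlH4, THF, 0 °C → reflux
Reagents that add atoms: none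
Why: Alkoxide-directed trans-hydroalumination of a propargylic alcohol gives only the (E)-alkene and leaves the stereocentre untouched.

Step 6
Reactants: 9 (S,E)-pent-2-ene-1,4-diol
Product: 10 (S,E)-5-[(tert-butyldimethylsilyl)oxy]pent-3-en-2-ol
Conditions: TBSCl (1.0 equiv), imidazole, CH2Cl2, −20 → 0 °C
Reagents that add atoms: tert-butyldimethylsilyl chloride, CC(C)(C)[Si](C)(C)Cl
Why: Selective silylation of the primary allylic hydroxyl over the secondary one on steric grounds.

Step 7
Reactants: 6 5-(1,3-dioxan-2-yl)-3,3-dimethylpentanoic acid; 10 (S,E)-5-[(tert-butyldimethylsilyl)oxy]pent-3-en-2-ol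
Product: 11 (2S,3E)-5-[(tert-butyldimethylsilyl)oxy]pent-3-en-2-yl 5-(1,3-dioxan-2-yl)-3,3-dimethylpentanoate
Conditions: DCC, DMAP (cat.), CH2Cl2, 0 °C → rt
Reagents that add atoms: none
Why: Steglich esterification joins the C1–C6 acid to the secondary allylic alcohol with retention at the carbinol carbon.

Step 8
Reactants: 11 (2S,3E)-5-[(tert-butyldimethylsilyl)oxy]pent-3-en-2-yl 5-(1,3-dioxan-2-yl)-3,3-dimethylpentanoate
Product: 14 (2S,3R,4E)-3-{[(tert-butyldimethylsilyl)oxy]methyl}-2-[4-(1,3-dioxan-2-yl)-2-methylbutan-2-yl]hex-4-enoic acid, via silyl ketene acetal 12 (not isolated), via trimethylsilyl ester 13 (not isolated)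
Conditions: LiN(iPr)2 (LDA), THF, −78 °C; Me3SiCl, −78 °C → rt, then 60 °C; then H2O, THF, rt
Reagents that add atoms: none
Why: Ireland–Claisen rearrangement: LDA in THF gives the enolate with the tert-alkyl group cis to the allylic oxygen, and the chair transition state with the carbinol methyl equatorial transfers the (S) configuration to C5 (and C10) while it forms the C5–C10 bond and the (E)-propenyl group.

Step 9
Reactants: 14 (2S,3R,4E)-3-{[(tert-butyldimethylsilyl)oxy]methyl}-2-[4-(1,3-dioxan-2-yl)-2-methylbutan-2-yl]hex-4-enoic acid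
Product: 15 tert-butyl (2S,3R,4E)-3-{[(tert-butyldimethylsilyl)oxy]methyl}-2-[4-(1,3-dioxan-2-yl)-2-methylbutan-2-yl]hex-4-enoate
Conditions: Me2NCH(OtBu)2, toluene, 80 °C
Reagents that add atoms: N,N-dimethylformamide di-tert-butyl acetal, CN(C)C(OC(C)(C)C)OC(C)(C)C
Why: O-tert-butylation of the carboxylate by the formamide acetal needs no attack at the crowded carbonyl and gives an ester that later resists hydride, lactonisation and base.

Step 10
Reactants: 15 tert-butyl (2S,3R,4E)-3-{[(tert-butyldimethylsilyl)oxy]methyl}-2-[4-(1,3-dioxan-2-yl)-2-methylbutan-2-yl]hex-4-enoate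
Product: 16 tert-butyl (2S,3R,4E)-2-[4-(1,3-dioxan-2-yl)-2-methylbutan-2-yl]-3-(hydroxymethyl)hex-4-enoate
Conditions: HF·pyridine, pyridine, THF, 0 °C → rt
Reagents that add atoms: none
Why: Buffered fluoride cleavage of the primary silyl ether is nearly neutral, so the acetal survives and the γ-hydroxy tert-butyl ester should not lactonise.

Step 11
Reactants: 16 tert-butyl (2S,3R,4E)-2-[4-(1,3-dioxan-2-yl)-2-methylbutan-2-yl]-3-(hydroxymethyl)hex-4-enoate
Product: 17 (2R,3S)-3-(tert-butoxycarbonyl)-6-(1,3-dioxan-2-yl)-4,4-dimethyl-2-[(E)-prop-1-enyl]hexanoic acid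
Conditions: TEMPO (cat.), PhI(OAc)2 (2.2 equiv), MeCN–H2O, rt
Reagents that add atoms: water, O
Why: Oxoammonium (TEMPO) oxidation takes the primary alcohol through the aldehyde hydrate to the C20 acid without touching the alkene, and any epimerisation at C10 is harmless because that centre is planarised in step 13.

Step 12
Reactants: 17 (2R,3S)-3-(tert-butoxycarbonyl)-6-(1,3-dioxan-2-yl)-4,4-dimethyl-2-[(E)-prop-1-enyl]hexanoic acid
Product: 18 (2R,3S)-3-(tert-butoxycarbonyl)-4,4-dimethyl-7-oxo-2-[(E)-prop-1-enyl]heptanoic acid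
Conditions: 2 M HCl, THF, rt
Reagents that add atoms: water, O
Why: Acid-catalysed acetal hydrolysis releases the C1 aldehyde, and the hindered tert-butyl ester survives dilute aqueous acid.

Step 13
Reactants: 18 (2R,3S)-3-(tert-butoxycarbonyl)-4,4-dimethyl-7-oxo-2-[(E)-prop-1-enyl]heptanoic acid
Product: 21 tert-butyl (1R,2R,6S)-3,3-dimethyl-8-oxo-1-[(E)-prop-1-enyl]-7-oxabicyclo[4.2.0]octane-2-carboxylate, via mixed anhydride 19 (not isolated), via acyl isothiouronium salt 20 (not isolated)
Conditions: TsCl (1.2 equiv), (R)-HBTM [(R)-2-phenyl-3,4-dihydro-2H-benzo[4,5]thiazolo[3,2-a]pyrimidine, 20 mol %], LiCl (1 equiv), iPr2NEt (4 equiv), CH2Cl2, rt, slow addition of 18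
Reagents that add atoms: none
Why: Proposed new method: TsCl converts the acid into mixed anhydride 19, which acylates the isothiourea to give 20; iPr2NEt removes the doubly activated C10–H (α to the acylammonium and allylic) to give a fully substituted ammonium dienolate held planar by the 1,5 O···S contact, this adds through C10 to the C1 aldehyde, and the aldolate attacks C20 to close the β-lactone and release the catalyst. The closest known reactions are the nucleophile-catalysed aldol-lactonisation of aldehyde acids and keto acids that carry a monosubstituted α-carbon and the Lewis-base-catalysed [2+2] addition of disubstituted ketenes to aldehydes; the new element is an α-alkyl-α-alkenyl ammonium enolate in the intramolecular mode. Ring A closes by a 6-(enolexo)-exo-trig aldol step through a chair with the C5 ester equatorial and C20 axial, and the β-lactone closes by 4-exo-trig acyl substitution. C10 is set by the catalyst, whose pseudo-axial phenyl group blocks one enolate face (on the working model that the propenyl group lies cis to the catalyst nitrogen and the C5 branch cis to O−), and this is also the face that lets the existing C5 centre keep its ester equatorial; C1 is set by the closed transition state, since only an aldolate syn to C20 can lactonise, which places the C1 oxygen cis to C20. The step needs α- and not γ-attack of the dienolate and no enolisation of the aldehyde: α-attack closes a six-membered ring whereas γ-attack would need an eight-membered one, and the amine base is too weak to remove C2–H or C5–H, so C5 is not scrambled.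

Step 14
Reactants: 21 tert-butyl (1R,2R,6S)-3,3-dimethyl-8-oxo-1-[(E)-prop-1-enyl]-7-oxabicyclo[4.2.0]octane-2-carboxylate
Product: 22 tert-butyl (1R,2S,3S)-3-hydroxy-2-(hydroxymethyl)-6,6-dimethyl-2-[(E)-prop-1-enyl]cyclohexane-1-carboxylate
Conditions: LiBH4, THF, 0 °C
Reagents that add atoms: none
Why: Hydride reduction of the strained β-lactone (acyl–oxygen cleavage, then reduction of the aldehyde) gives the C1,C20-diol with C1 and C10 unchanged, the hindered tert-butyl ester being inert to LiBH4.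

Step 15
Reactants: 22 tert-butyl (1R,2S,3S)-3-hydroxy-2-(hydroxymethyl)-6,6-dimethyl-2-[(E)-prop-1-enyl]cyclohexane-1-carboxylate
Product: 23 tert-butyl (1R,2S,3S)-2-{[(tert-butyldimethylsilyl)oxy]methyl}-3-hydroxy-6,6-dimethyl-2-[(E)-prop-1-enyl]cyclohexane-1-carboxylate
Conditions: TBSCl, imidazole, DMF, 0 °C
Reagents that add atoms: tert-butyldimethylsilyl chloride, CC(C)(C)[Si](C)(C)Cl
Why: Selective silylation of the primary C20 hydroxyl over the secondary C1 hydroxyl.

Step 16
Reactants: 23 tert-butyl (1R,2S,3S)-2-{[(tert-butyldimethylsilyl)oxy]methyl}-3-hydroxy-6,6-dimethyl-2-[(E)-prop-1-enyl]cyclohexane-1-carboxylate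
Product: 24 tert-butyl (1R,2S,3S)-3-acetoxy-2-{[(tert-butyldimethylsilyl)oxy]methyl}-6,6-dimethyl-2-[(E)-prop-1-enyl]cyclohexane-1-carboxylate
Conditions: Ac2O, DMAP, Et3N, CH2Cl2, rt
Reagents that add atoms: acetic anhydride, CC(=O)OC(C)=O
Why: DMAP-catalysed acetylation installs the C1 acetate of the target with retention and blocks later attack of the C1 oxygen on the C7 lactone.

Step 17
Reactants: 24 tert-butyl (1R,2S,3S)-3-acetoxy-2-{[(tert-butyldimethylsilyl)oxy]methyl}-6,6-dimethyl-2-[(E)-prop-1-enyl]cyclohexane-1-carboxylate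
Product: 25 tert-butyl (1R,2S,3S)-3-acetoxy-2-(hydroxymethyl)-6,6-dimethyl-2-[(E)-prop-1-enyl]cyclohexane-1-carboxylate
Conditions: HF·pyridine, pyridine, THF, 0 °C → rt
Reagents that add atoms: none
Why: Buffered fluoride desilylation frees C20–OH under non-basic conditions, so the acetate should not migrate from O1 to O20.

Step 18
Reactants: 25 tert-butyl (1R,2S,3S)-3-acetoxy-2-(hydroxymethyl)-6,6-dimethyl-2-[(E)-prop-1-enyl]cyclohexane-1-carboxylate; 26 2,2,6-trimethyl-4H-1,3-dioxin-4-one
Product: 28 tert-butyl (1R,2S,3S)-3-acetoxy-6,6-dimethyl-2-{[(3-oxobutanoyl)oxy]methyl}-2-[(E)-prop-1-enyl]cyclohexane-1-carboxylate, via acetylketene 27 (not isolated)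
Conditions: toluene, 110 °C
Reagents that add atoms: none
Why: Thermal retro-Diels–Alder cleavage of the dioxinone gives acetylketene, which acylates the primary alcohol to the acetoacetate under neutral conditions and so brings in C7, C8, C15 and C16.

Step 19
Reactants: 28 tert-butyl (1R,2S,3S)-3-acetoxy-6,6-dimethyl-2-{[(3-oxobutanoyl)oxy]methyl}-2-[(E)-prop-1-enyl]cyclohexane-1-carboxylate
Product: 29 tert-butyl (1R,2R,3S)-3-acetoxy-2-formyl-6,6-dimethyl-2-{[(3-oxobutanoyl)oxy]methyl}cyclohexane-1-carboxylate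
Conditions: O3, CH2Cl2–MeOH, −78 °C (indicator end point); then Me2S, −78 °C → rt
Reagents that add atoms: ozone, [O-][O+]=O
Why: Ozonolysis with reductive work-up cleaves the propenyl group to the C9 aldehyde, which cannot enolise because C10 is quaternary.

Step 20
Reactants: 29 tert-butyl (1R,2R,3S)-3-acetoxy-2-formyl-6,6-dimethyl-2-{[(3-oxobutanoyl)oxy]methyl}cyclohexane-1-carboxylate
Product: 30 tert-butyl 11-acetoxy-4-acetyl-8,8-dimethyl-3-oxo-2-oxaspiro[5.5]undec-4-ene-7-carboxylate [(1S,5R,10S) by target numbering; C8=C9 alkylidene lactone]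
Conditions: piperidine (cat.), AcOH (cat.), 4 Å MS, CH2Cl2, rt
Reagents that add atoms: none
Why: Intramolecular Knoevenagel condensation of the acetoacetate with the non-enolisable C9 aldehyde closes the six-membered lactone as a 3-acetyl-5,6-dihydropyran-2-one.

Step 21
Reactants: 30 tert-butyl 11-acetoxy-4-acetyl-8,8-dimethyl-3-oxo-2-oxaspiro[5.5]undec-4-ene-7-carboxylate; 31 buta-1,3-diene
Product: 32 Diels–Alder adduct [(1S,5R,8S,9S,10S) by target numbering: ring A as in 30; spiro δ-lactone C10–C20–O–C7(=O)–C8–C9; cyclohexene ring C (C8–C14–C13=C12–C11–C9) cis-fused to the lactone with C11 and C14 on the C1 side; acetyl group (C15, C16) on C8 on the C5 side]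
Conditions: ZnCl2, CH2Cl2, −20 °C → rt, sealed tube
Reagents that add atoms: none
Why: Diels–Alder reaction of a ZnCl2-chelated alkylidene β-keto lactone (a doubly activated dienophile): suprafacial addition sets C8 and C9 together with C11 and C14 cis, and the diene should add to the face of C8=C9 anti to the C10–C5 bond, whose C5 carries the tert-butyl ester beside the gem-dimethyl carbon, that is, on the side of the smaller C1 acetate.

Step 22
Reactants: 32 Diels–Alder adduct
Product: 33 tert-butyldimethylsilyl enol ether of 32 [C15(OTBS)=C16H2; otherwise as 32]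
Conditions: TBSOTf, Et3N, CH2Cl2, −78 → 0 °C
Reagents that add atoms: tert-butyldimethylsilyl trifluoromethanesulfonate, CC(C)(C)[Si](C)(C)OS(=O)(=O)C(F)(F)F
Why: Soft enolisation of the methyl ketone, whose only α-hydrogens are on C16 because C8 is quaternary.

Step 23
Reactants: 33 tert-butyldimethylsilyl enol ether of 32
Product: 34 tetracyclic ketone [(1S,5R,8S,9S,10S,13R) by target numbering: ring D closed as the bicyclo[3.2.1]octan-15-one with C16H2 and a C11=C12 double bond]
Conditions: Pd(OAc)2 (1.1 equiv), MeCN, rt → 40 °C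
Reagents that add atoms: none
Why: Oxidative cycloalkenylation of a silyl enol ether with Pd(OAc)2 (transmetallation to a divalent palladium enolate, 5-exo carbopalladation of C12=C13, β-hydride elimination towards C11) forms C13–C16 and closes ring D, and C13 follows from C8 because the two-carbon bridge can span only one face of ring C.

Step 24
Reactants: 34 tetracyclic ketone
Product: 37 16-methylene-15-ketone [(1S,5R,8S,9S,10S,13S) by target numbering; C16=C17 exocyclic; C11=C12 retained], via Mannich base 35 (not isolated), via methiodide 36 (not isolated)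
Conditions: LiN(SiMe3)2, THF, −78 °C; CH2=NMe2+ I−, −78 °C → rt; MeI, CH2Cl2, rt; aq NaHCO3
Reagents that add atoms: Eschenmoser's salt (N,N-dimethylmethyleneiminium iodide), C=[N+](C)C.[I-]
Why: Mannich reaction of the ketone enolate (C16 is the only enolisable ketone position and the ketone is far more acidic than the acetate) with the iminium salt, then quaternisation and E1cB elimination, gives the α-methylene ketone and brings in C17.

Step 25
Reactants: 37 16-methylene-15-ketone
Product: 38 enone acid [as 37 with C6 as the free carboxylic acid]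
Conditions: CF3CO2H, CH2Cl2, 0 °C → rt
Reagents that add atoms: none
Why: Acidolysis of the tert-butyl ester with loss of isobutene leaves acetate, lactone and enone untouched, and it is done before C16 becomes an epimerisable centre.

Step 26
Reactants: 38 enone acid
Product: 39 target CNP0161834.1 [(1S,5R,8S,9S,10S,13R,16R) by target numbering]
Conditions: H2 (1 atm), PtO2, EtOAc, rt
Reagents that add atoms: none
Why: Heterogeneous hydrogenation saturates C11=C12 and adds H2 to the exocyclic C16=C17 bond from the exo face of the bicyclo[3.2.1]octane (the side of the C14 bridge), which places the C17 methyl on the side of C11 and C12 as required; platinum is chosen to limit double-bond migration towards C9.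

**Compound list**

1 | diethyl 2-(propan-2-ylidene)malonate | CCOC(=O)C(=C(C)C)C(=O)OCC | starting material
2 | 2-(2-bromoethyl)-1,3-dioxane | BrCCC1OCCCO1 | starting material
3 | [2-(1,3-dioxan-2-yl)ethyl]magnesium bromide | Br[Mg]CCC1OCCCO1 | intermediate (not isolated)
4 | diethyl 2-[4-(1,3-dioxan-2-yl)-2-methylbutan-2-yl]malonate | CCOC(=O)C(C(=O)OCC)C(C)(C)CCC1OCCCO1 | intermediate
5 | ethyl 5-(1,3-dioxan-2-yl)-3,3-dimethylpentanoate | CCOC(=O)CC(C)(C)CCC1OCCCO1 | intermediate
6 | 5-(1,3-dioxan-2-yl)-3,3-dimethylpentanoic acid | OC(=O)CC(C)(C)CCC1OCCCO1 | intermediate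
7 | (S)-but-3-yn-2-ol | C[C@H](O)C#C | starting material
8 | (S)-pent-2-yne-1,4-diol | C[C@H](O)C#CCO | intermediate
9 | (S,E)-pent-2-ene-1,4-diol | C[C@H](O)/C=C/CO | intermediate
10 | (S,E)-5-[(tert-butyldimethylsilyl)oxy]pent-3-en-2-ol | C[C@H](O)/C=C/CO[Si](C)(C)C(C)(C)C | intermediate
11 | (2S,3E)-5-[(tert-butyldimethylsilyl)oxy]pent-3-en-2-yl 5-(1,3-dioxan-2-yl)-3,3-dimethylpentanoate | C[C@H](OC(=O)CC(C)(C)CCC1OCCCO1)/C=C/CO[Si](C)(C)C(C)(C)C | intermediate
12 | trimethylsilyl ketene acetal of 11 (tert-alkyl group cis to the allylic oxygen) | C[C@H](O/C(O[Si](C)(C)C)=C\C(C)(C)CCC1OCCCO1)/C=C/CO[Si](C)(C)C(C)(C)C | intermediate (not isolated)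
13 | trimethylsilyl ester of 14 | O1CCCOC1CCC(C)(C)[C@@H](C(=O)O[Si](C)(C)C)[C@@H](/C=C/C)CO[Si](C)(C)C(C)(C)C | intermediate (not isolated)
14 | (2S,3R,4E)-3-{[(tert-butyldimethylsilyl)oxy]methyl}-2-[4-(1,3-dioxan-2-yl)-2-methylbutan-2-yl]hex-4-enoic acid | O1CCCOC1CCC(C)(C)[C@@H](C(=O)O)[C@@H](/C=C/C)CO[Si](C)(C)C(C)(C)C | intermediate
15 | tert-butyl (2S,3R,4E)-3-{[(tert-butyldimethylsilyl)oxy]methyl}-2-[4-(1,3-dioxan-2-yl)-2-methylbutan-2-yl]hex-4-enoate | O1CCCOC1CCC(C)(C)[C@@H](C(=O)OC(C)(C)C)[C@@H](/C=C/C)CO[Si](C)(C)C(C)(C)C | intermediate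
16 | tert-butyl (2S,3R,4E)-2-[4-(1,3-dioxan-2-yl)-2-methylbutan-2-yl]-3-(hydroxymethyl)hex-4-enoate | O1CCCOC1CCC(C)(C)[C@@H](C(=O)OC(C)(C)C)[C@@H](/C=C/C)CO | intermediate
17 | (2R,3S)-3-(tert-butoxycarbonyl)-6-(1,3-dioxan-2-yl)-4,4-dimethyl-2-[(E)-prop-1-enyl]hexanoic acid | O1CCCOC1CCC(C)(C)[C@@H](C(=O)OC(C)(C)C)[C@@H](/C=C/C)C(=O)O | intermediate
18 | (2R,3S)-3-(tert-butoxycarbonyl)-4,4-dimethyl-7-oxo-2-[(E)-prop-1-enyl]heptanoic acid (key-step precursor) | O=CCCC(C)(C)[C@@H](C(=O)OC(C)(C)C)[C@@H](/C=C/C)C(=O)O | intermediate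
19 | mixed anhydride of 18 with 4-methylbenzenesulfonic acid | O=CCCC(C)(C)[C@@H](C(=O)OC(C)(C)C)[C@@H](/C=C/C)C(=O)OS(=O)(=O)c1ccc(C)cc1 | intermediate (not isolated)
20 | N-acyl isothiouronium tosylate from 19 and (R)-HBTM | O=CCCC(C)(C)[C@@H](C(=O)OC(C)(C)C)[C@@H](/C=C/C)C(=O)[N+]1=C2Sc3ccccc3N2CC[C@@H]1c1ccccc1.Cc1ccc(cc1)S(=O)(=O)[O-] | intermediate (not isolated)
21 | tert-butyl (1R,2R,6S)-3,3-dimethyl-8-oxo-1-[(E)-prop-1-enyl]-7-oxabicyclo[4.2.0]octane-2-carboxylate (key-step product) | O=C2O[C@H]1CCC(C)(C)[C@@H](C(=O)OC(C)(C)C)[C@]12/C=C/C | intermediate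
22 | tert-butyl (1R,2S,3S)-3-hydroxy-2-(hydroxymethyl)-6,6-dimethyl-2-[(E)-prop-1-enyl]cyclohexane-1-carboxylate | O[C@H]1CCC(C)(C)[C@@H](C(=O)OC(C)(C)C)[C@@]1(/C=C/C)CO | intermediate
23 | tert-butyl (1R,2S,3S)-2-{[(tert-butyldimethylsilyl)oxy]methyl}-3-hydroxy-6,6-dimethyl-2-[(E)-prop-1-enyl]cyclohexane-1-carboxylate | O[C@H]1CCC(C)(C)[C@@H](C(=O)OC(C)(C)C)[C@@]1(/C=C/C)CO[Si](C)(C)C(C)(C)C | intermediate
24 | tert-butyl (1R,2S,3S)-3-acetoxy-2-{[(tert-butyldimethylsilyl)oxy]methyl}-6,6-dimethyl-2-[(E)-prop-1-enyl]cyclohexane-1-carboxylate | CC(=O)O[C@H]1CCC(C)(C)[C@@H](C(=O)OC(C)(C)C)[C@@]1(/C=C/C)CO[Si](C)(C)C(C)(C)C | intermediate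
25 | tert-butyl (1R,2S,3S)-3-acetoxy-2-(hydroxymethyl)-6,6-dimethyl-2-[(E)-prop-1-enyl]cyclohexane-1-carboxylate | CC(=O)O[C@H]1CCC(C)(C)[C@@H](C(=O)OC(C)(C)C)[C@@]1(/C=C/C)CO | intermediate
26 | 2,2,6-trimethyl-4H-1,3-dioxin-4-one | CC1=CC(=O)OC(C)(C)O1 | starting material
27 | acetylketene | CC(=O)C=C=O | intermediate (not isolated)
28 | tert-butyl (1R,2S,3S)-3-acetoxy-6,6-dimethyl-2-{[(3-oxobutanoyl)oxy]methyl}-2-[(E)-prop-1-enyl]cyclohexane-1-carboxylate | CC(=O)O[C@H]1CCC(C)(C)[C@@H](C(=O)OC(C)(C)C)[C@@]1(/C=C/C)COC(=O)CC(C)=O | intermediate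
29 | tert-butyl (1R,2R,3S)-3-acetoxy-2-formyl-6,6-dimethyl-2-{[(3-oxobutanoyl)oxy]methyl}cyclohexane-1-carboxylate | CC(=O)O[C@H]1CCC(C)(C)[C@@H](C(=O)OC(C)(C)C)[C@@]1(C=O)COC(=O)CC(C)=O | intermediate
30 | tert-butyl 11-acetoxy-4-acetyl-8,8-dimethyl-3-oxo-2-oxaspiro[5.5]undec-4-ene-7-carboxylate, (1S,5R,10S) by target numbering | CC(=O)O[C@H]1CCC(C)(C)[C@@H](C(=O)OC(C)(C)C)[C@@]12COC(=O)C(C(C)=O)=C2 | intermediate
31 | buta-1,3-diene | C=CC=C | starting material
32 | Diels–Alder adduct: ring C cyclohexene (C12=C13) cis-fused to the spiro δ-lactone, C8 acetyl, (1S,5R,8S,9S,10S) by target numbering | CC(=O)O[C@H]1CCC(C)(C)[C@@H](C(=O)OC(C)(C)C)[C@@]12COC(=O)[C@@]1(C(C)=O)CC=CC[C@H]12 | intermediate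
33 | tert-butyldimethylsilyl enol ether of 32, C15(OTBS)=C16H2 | CC(=O)O[C@H]1CCC(C)(C)[C@@H](C(=O)OC(C)(C)C)[C@@]12COC(=O)[C@@]1(C(=C)O[Si](C)(C)C(C)(C)C)CC=CC[C@H]12 | intermediate
34 | tetracyclic 15-ketone with ring D closed (C13–C16), C16H2, C11=C12, (1S,5R,8S,9S,10S,13R) by target numbering | CC(=O)O[C@H]1CCC(C)(C)[C@@H](C(=O)OC(C)(C)C)[C@@]12COC(=O)[C@@]13C[C@@H](C=C[C@H]12)CC3=O | intermediate
35 | Mannich base of 34, C16–CH2NMe2 (C16 epimers) | CC(=O)O[C@H]1CCC(C)(C)[C@@H](C(=O)OC(C)(C)C)[C@@]12COC(=O)[C@@]13C[C@@H](C=C[C@H]12)C(CN(C)C)C3=O | intermediate (not isolated)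
36 | methiodide of 35 | CC(=O)O[C@H]1CCC(C)(C)[C@@H](C(=O)OC(C)(C)C)[C@@]12COC(=O)[C@@]13C[C@@H](C=C[C@H]12)C(C[N+](C)(C)C)C3=O.[I-] | intermediate (not isolated)
37 | 16-methylene-15-ketone tert-butyl ester with C11=C12, (1S,5R,8S,9S,10S,13S) by target numbering | CC(=O)O[C@H]1CCC(C)(C)[C@@H](C(=O)OC(C)(C)C)[C@@]12COC(=O)[C@@]13C[C@@H](C=C[C@H]12)C(=C)C3=O | intermediate
38 | 16-methylene-15-ketone C6 acid with C11=C12, (1S,5R,8S,9S,10S,13S) by target numbering | CC(=O)O[C@H]1CCC(C)(C)[C@@H](C(=O)O)[C@@]12COC(=O)[C@@]13C[C@@H](C=C[C@H]12)C(=C)C3=O | intermediate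
39 | CNP0161834.1: (1S,5R,8S,9S,10S,13R,16R)-1-acetoxy-15-oxo-6,7-seco-ent-kauran-7,20-olid-6-oic acid | CC(=O)O[C@H]1CCC(C)(C)[C@@H](C(=O)O)[C@@]12COC(=O)[C@@]13C[C@@H](CC[C@H]12)[C@@H](C)C3=O | target

**Totals**

Total step count: 26. Longest linear sequence: 23 steps (steps 1–3 or 4–6, then 7–26).

**Steps most likely to fail**

Step 13 (the step marked as a new method). Deprotonation at the fully substituted C10 may be slow, so that intermolecular acylation or ketene dimerisation competes; the catalyst may fail to dominate the C5 centre, or the enolate may adopt the other geometry, which would reverse the facial sense at C10 and C1; γ-protonation may move the alkene into conjugation. The fallback uses known chemistry, a samarium Reformatsky aldol, and sets out from 17. The acid is esterified with Me3SiCHN2 to the methyl ester F1. Its C10 dienolate (LiN(SiMe3)2, THF, −78 °C) is brominated with CBr4 to the α-bromo ester F2, and the acetal is hydrolysed (2 M HCl, THF) to the bromo aldehyde F3. SmI2 in THF at −78 °C then forms the samarium dienolate, which adds through C10 to the C1 aldehyde in a chelated chair that holds the C1 oxygen cis to C20, giving the cis hydroxy diester F4 under control by C5 alone. LiBH4 reduces the methyl ester next to the free hydroxyl and leaves the tert-butyl ester, and the route is rejoined at diol 22.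

Step 21. The diene may add to the wrong face of C8=C9 (syn to C5), or the cycloaddition may be too slow at the neopentyl C9 so that the dienophile decomposes. The fallback delivers the diene from the C1 oxygen and sets out from 22. Selective acetoacetylation of the primary hydroxyl with 26 (via 27) gives the hydroxy acetoacetate F5, ozonolysis gives the aldehyde F6, and Knoevenagel closure gives the alkylidene lactone with free C1–OH F7. Separately, 2-chlorobuta-1,3-diene and Mg give buta-1,3-dien-2-ylmagnesium chloride F8, which with Me2SiCl2 gives chloro(buta-1,3-dien-2-yl)dimethylsilane F9. Silylation of F7 with F9 (imidazole, CH2Cl2) gives the dienylsilyl ether F10. Heating in toluene brings about a silicon-tethered (type 2) intramolecular Diels–Alder reaction, in which the tether can reach only the C1 face and only joins C11 to C9, giving the bridged silacycle F11. Bu4NF in wet THF cleaves both Si–O and vinyl C–Si bonds to give the C1 alcohol F12, and acetylation (Ac2O, DMAP) returns to the route at 32.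

Step 23. The enol silane may be protodesilylated without C–C bond formation, the palladium enolate may close onto C12 to give the bicyclo[2.2.2]octane, or the new alkene may migrate towards C9. The fallback is a Heck closure and sets out from 32. The acetyl group is taken through the Mannich base F13 (LiN(SiMe3)2; Eschenmoser's salt) and the methiodide F14 (MeI) to the vinyl ketone F15 (aq NaHCO3). α-Iodination with I2 and pyridine gives the α-iodo enone F16. A 5-exo Heck cyclisation (Pd(OAc)2, PPh3, Ag2CO3, MeCN, 80 °C) joins C16 to C13, β-hydride elimination gives C11=C12, and the route is rejoined directly at 37.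

**Further compounds**

F1 | step 13 | methyl ester of 17 at C20 | O1CCCOC1CCC(C)(C)[C@@H](C(=O)OC(C)(C)C)[C@@H](/C=C/C)C(=O)OC
F2 | step 13 | C10 bromide of F1 (either C10 epimer) | O1CCCOC1CCC(C)(C)[C@@H](C(=O)OC(C)(C)C)C(Br)(/C=C/C)C(=O)OC
F3 | step 13 | bromo aldehyde from F2 (C1 aldehyde) | O=CCCC(C)(C)[C@@H](C(=O)OC(C)(C)C)C(Br)(/C=C/C)C(=O)OC
F4 | step 13 | 1-tert-butyl 2-methyl (1R,2R,3S)-3-hydroxy-6,6-dimethyl-2-[(E)-prop-1-enyl]cyclohexane-1,2-dicarboxylate | O[C@H]1CCC(C)(C)[C@@H](C(=O)OC(C)(C)C)[C@@]1(/C=C/C)C(=O)OC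
F5 | step 21 | C20 acetoacetate of diol 22 with free C1–OH | O[C@H]1CCC(C)(C)[C@@H](C(=O)OC(C)(C)C)[C@@]1(/C=C/C)COC(=O)CC(C)=O
F6 | step 21 | C9 aldehyde from F5 | O[C@H]1CCC(C)(C)[C@@H](C(=O)OC(C)(C)C)[C@@]1(C=O)COC(=O)CC(C)=O
F7 | step 21 | alkylidene lactone as 30 with free C1–OH | O[C@H]1CCC(C)(C)[C@@H](C(=O)OC(C)(C)C)[C@@]12COC(=O)C(C(C)=O)=C2
F8 | step 21 | buta-1,3-dien-2-ylmagnesium chloride | C=CC(=C)[Mg]Cl
F9 | step 21 | chloro(buta-1,3-dien-2-yl)dimethylsilane | C=CC(=C)[Si](C)(C)Cl
F10 | step 21 | C1 (buta-1,3-dien-2-yl)dimethylsilyl ether of F7 | C=CC(=C)[Si](C)(C)O[C@H]1CCC(C)(C)[C@@H](C(=O)OC(C)(C)C)[C@@]12COC(=O)C(C(C)=O)=C2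
F11 | step 21 | intramolecular Diels–Alder adduct with an O1–SiMe2–C12 bridge | C[Si]4(C)O[C@H]1CCC(C)(C)[C@@H](C(=O)OC(C)(C)C)[C@@]12COC(=O)[C@@]1(C(C)=O)CC=C4C[C@H]12
F12 | step 21 | C1 alcohol corresponding to 32 | O[C@H]1CCC(C)(C)[C@@H](C(=O)OC(C)(C)C)[C@@]12COC(=O)[C@@]1(C(C)=O)CC=CC[C@H]12
F13 | step 23 | Mannich base of 32, C8–CO–CH2CH2NMe2 | CC(=O)O[C@H]1CCC(C)(C)[C@@H](C(=O)OC(C)(C)C)[C@@]12COC(=O)[C@@]1(C(=O)CCN(C)C)CC=CC[C@H]12
F14 | step 23 | methiodide of F13 | CC(=O)O[C@H]1CCC(C)(C)[C@@H](C(=O)OC(C)(C)C)[C@@]12COC(=O)[C@@]1(C(=O)CC[N+](C)(C)C)CC=CC[C@H]12.[I-]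
F15 | step 23 | vinyl ketone, C8–CO–CH=CH2 | CC(=O)O[C@H]1CCC(C)(C)[C@@H](C(=O)OC(C)(C)C)[C@@]12COC(=O)[C@@]1(C(=O)C=C)CC=CC[C@H]12
F16 | step 23 | α-iodo enone, C8–CO–C(I)=CH2 | CC(=O)O[C@H]1CCC(C)(C)[C@@H](C(=O)OC(C)(C)C)[C@@]12COC(=O)[C@@]1(C(=O)C(I)=C)CC=CC[C@H]12
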